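## Retrosynthetic overview

1. The last bond made is C20–OAc. The CH2–O and C1–H bonds are cut together, giving a 1-methylene tetralin plus "H−/AcO+" (copper hydride hydroacetoxylation, which also sets C1).
2. C1=CH2 comes from C1=O, that is, from an 8-hydroxy-1-tetralone-6-carboxylic acid.
3. Ring A is cut at C4a–C5 and C8a–C8, giving the ring B enone and the four-carbon donor PhS(O)CH2–C(CO2H)=CH–CO2Me, made from monomethyl itaconate.
4. The ring B enone comes from (S)-citronellal (C11 and the side chain) and methyl vinyl ketone. The C4–C3 bond sets C4, and an aldol condensation closes the ring.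
5. Ring B is formed first, then ring A. The stereocentres are set in the order C11 (chiral pool), C4 (organocatalyst), C1 (copper catalyst).

Labels: C1 bears CH2OAc (C20). C4 bears the side chain. C6 carries CO2H and C8 carries OH. C11 is the side-chain stereocentre. The target is 1R,4S,11S, with the C1 and C4 substituents trans.

The DTBM-SEGPHOS enantiomer used is the one that adds Cu–H to the alkene face syn to the C4 substituent. It must be identified once by running both antipodes.

## Route

Step 1
Reactants: 1 monomethyl itaconate (4-methyl hydrogen 2-methylidenebutanedioate)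
Product: 3 (Z)-2-(bromomethyl)-4-methoxy-4-oxobut-2-enoic acid (fumarate geometry: CO2H and CO2Me trans), via dibromo acid 2 (not isolated)
Conditions: Br2, CH2Cl2, 0 °C to rt; then Et3N (2.2 equiv), Et2O, 0 °C; cold 1 M HCl
Reagents that add atoms: bromine BrBr
Why: Electrophilic bromine addition to the 1,1-disubstituted alkene, then E2 dehydrobromination (tertiary bromide plus the acidic H alpha to the ester), gives the conjugated fumarate-type alkene, which is the usual entry to bromomethylfumarates.

Step 2
Reactants: 3 (Z)-2-(bromomethyl)-4-methoxy-4-oxobut-2-enoic acid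
Product: 5 (Z)-4-methoxy-4-oxo-2-[(phenylsulfinyl)methyl]but-2-enoic acid (racemic at sulfur), via sulfide 4 (not isolated)
Conditions: PhSH (1.05 equiv), Et3N (2.1 equiv), CH2Cl2, 0 °C to rt; solvent swap; then NaIO4 (1.05 equiv), MeOH–H2O, 0 °C to rt; acidify
Reagents that add atoms: thiophenol Sc1ccccc1; sodium periodate [Na+].[O-]I(=O)(=O)=O
Why: Allylic substitution by thiolate (direct SN2, or double SN2′ through the ammonium salt) ends at the conjugated thermodynamic isomer, and periodate S-oxidation stops at the sulfoxide without creating any stereocentre of the target.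

Step 3
Reactants: 6 (S)-citronellal; 7 methyl vinyl ketone
Product: 9 (4S)-4-[(2S)-6-methylhept-5-en-2-yl]cyclohex-2-en-1-one, via keto aldehyde 8 (not isolated)
Conditions: (S)-diphenylprolinol methyl ether (5 mol %), ethyl 3,4-dihydroxybenzoate (20 mol %), neat, 4 °C; strip excess 7; then KOH, n-Bu4NOH (cat.), THF–Et2O–H2O, reflux
Reagents that add atoms: none
Why: In this enamine-catalysed Michael addition the (S)-catalyst shields one enamine face and sets C4 as S beside the chiral-pool C11 (about 9:1, minor epimer removed by chromatography), and the intramolecular aldol condensation (Robinson-type annulation) closes ring B.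

Step 4
Reactants: 9 (4S)-4-[(2S)-6-methylhept-5-en-2-yl]cyclohex-2-en-1-one; 5 (Z)-4-methoxy-4-oxo-2-[(phenylsulfinyl)methyl]but-2-enoic acid
Product: 11 (8S)-4-hydroxy-8-[(2S)-6-methylhept-5-en-2-yl]-5-oxo-5,6,7,8-tetrahydronaphthalene-2-carboxylic acid, via sulfinyl diketone 10 (not isolated)
Conditions: 5 (1.2 equiv), LDA (2.5 equiv), THF, −78 °C; add 9; −78 °C to rt, 3 h; then 65 °C, 2 h; 1 M HCl
Reagents that add atoms: none
Why: In this Hauser-type sulfoxide annulation the alpha-sulfinyl carbanion adds 1,4 to C4a, the ketone enolate closes ring A by Dieckmann-type acylation on the cis methyl ester (the carboxylate cannot be acylated, and the wrong-site Michael adduct can only revert), and syn-elimination of PhSOH followed by enolisation aromatises the ring without touching C4 or C11.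

Step 5
Reactants: 11 (8S)-4-hydroxy-8-[(2S)-6-methylhept-5-en-2-yl]-5-oxo-5,6,7,8-tetrahydronaphthalene-2-carboxylic acid
Product: 12 (8S)-4-hydroxy-5-methylidene-8-[(2S)-6-methylhept-5-en-2-yl]-5,6,7,8-tetrahydronaphthalene-2-carboxylic acid
Conditions: MePPh3Br (6 equiv), KOtBu (5.8 equiv), THF, 0 °C to 60 °C; cold citric acid work-up
Reagents that add atoms: methyltriphenylphosphonium bromide C[P+](c1ccccc1)(c1ccccc1)c1ccccc1.[Br-]
Why: Wittig methylenation with excess ylide (the first two equivalents only deprotonate CO2H and OH) works on ortho-hydroxyaryl ketones, and the acid-free conditions keep the alkene exocyclic and C4 intact.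

Step 6
Reactants: 12 (8S)-4-hydroxy-5-methylidene-8-[(2S)-6-methylhept-5-en-2-yl]-5,6,7,8-tetrahydronaphthalene-2-carboxylic acid
Product: 15 (5R,8S)-5-(acetyloxymethyl)-4-hydroxy-8-[(2S)-6-methylhept-5-en-2-yl]-5,6,7,8-tetrahydronaphthalene-2-carboxylic acid (target), via bis-silyl alkene 13 (not isolated), via bis-silyl acetate 14 (not isolated)
Conditions: Cu(OAc)2 (5 mol %), DTBM-SEGPHOS (5.5 mol %, whichever enantiomer delivers R at C1), HSiMe(OMe)2 (6 equiv), THF, rt, 1 h (H2 evolution); then tBuOOAc (1.8 equiv, syringe pump), 40 °C, 12 h; MeOH–H2O, citric acid, rt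
Reagents that add atoms: tert-butyl peracetate CC(=O)OOC(C)(C)C
Why: Proposed new method: catalyst-controlled anti-Markovnikov hydroacetoxylation, in which L*CuH first masks CO2H and OH by dehydrogenative silylation, then adds across the 1,1-disubstituted styrene (Cu on CH2, H on C1 from the face syn to the C4 chain, giving 1R and the trans product, while the trisubstituted alkene is inert), the primary alkyl of monovalent copper inserts into the O–O bond of the perester to give an alkyl acetate tert-butoxide complex of trivalent copper, C–OAc reductive elimination forms the key bond, and L*CuOtBu plus silane regenerates L*CuH; the closest known reactions are the copper hydride anti-Markovnikov hydroamination of 1,1-disubstituted alkenes with O-benzoylhydroxylamines and Kharasch–Sosnovsky acyloxylation with peresters.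

## Compound list

1 | monomethyl itaconate | C=C(CC(=O)OC)C(=O)O | starting material
2 | 2-bromo-2-(bromomethyl)-4-methoxy-4-oxobutanoic acid (racemic) | OC(=O)C(Br)(CBr)CC(=O)OC | intermediate
3 | (Z)-2-(bromomethyl)-4-methoxy-4-oxobut-2-enoic acid | COC(=O)/C=C(/C(=O)O)CBr | intermediate
4 | (Z)-4-methoxy-4-oxo-2-[(phenylsulfanyl)methyl]but-2-enoic acid | COC(=O)/C=C(/C(=O)O)CSc1ccccc1 | intermediate
5 | (Z)-4-methoxy-4-oxo-2-[(phenylsulfinyl)methyl]but-2-enoic acid | COC(=O)/C=C(/C(=O)O)CS(=O)c1ccccc1 | intermediate
6 | (S)-citronellal | O=CC[C@@H](C)CCC=C(C)C | starting material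
7 | methyl vinyl ketone | C=CC(C)=O | starting material
8 | (2S)-2-[(2S)-6-methylhept-5-en-2-yl]-5-oxohexanal | CC(=O)CC[C@@H]([C@@H](C)CCC=C(C)C)C=O | intermediate
9 | (4S)-4-[(2S)-6-methylhept-5-en-2-yl]cyclohex-2-en-1-one | O=C1CC[C@@H]([C@@H](C)CCC=C(C)C)C=C1 | intermediate
10 | Michael–Dieckmann adduct (bicyclic 1,8-dione, 5-phenylsulfinyl, 6-carboxylic acid; new centres as a mixture) | O=C1CC[C@@H]([C@@H](C)CCC=C(C)C)C2C1C(=O)C=C(C(=O)O)C2S(=O)c1ccccc1 | intermediate
11 | (8S)-4-hydroxy-8-[(2S)-6-methylhept-5-en-2-yl]-5-oxo-5,6,7,8-tetrahydronaphthalene-2-carboxylic acid | O=C1CC[C@@H]([C@@H](C)CCC=C(C)C)c2cc(C(=O)O)cc(O)c21 | intermediate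
12 | (8S)-4-hydroxy-5-methylidene-8-[(2S)-6-methylhept-5-en-2-yl]-5,6,7,8-tetrahydronaphthalene-2-carboxylic acid | C=C1CC[C@@H]([C@@H](C)CCC=C(C)C)c2cc(C(=O)O)cc(O)c21 | intermediate
13 | bis[dimethoxy(methyl)silyl] ester/ether of 12 | C=C1CC[C@@H]([C@@H](C)CCC=C(C)C)c2cc(C(=O)O[Si](C)(OC)OC)cc(O[Si](C)(OC)OC)c21 | intermediate
14 | bis[dimethoxy(methyl)silyl] ester/ether of 15 | CC(=O)OC[C@@H]1CC[C@@H]([C@@H](C)CCC=C(C)C)c2cc(C(=O)O[Si](C)(OC)OC)cc(O[Si](C)(OC)OC)c21 | intermediate
15 | (5R,8S)-5-(acetyloxymethyl)-4-hydroxy-8-[(2S)-6-methylhept-5-en-2-yl]-5,6,7,8-tetrahydronaphthalene-2-carboxylic acid | CC(=O)OC[C@@H]1CC[C@@H]([C@@H](C)CCC=C(C)C)c2cc(C(=O)O)cc(O)c21 | target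

## Step count and risks

Total step count: 6.
Longest linear sequence: 5 (steps 1, 2, 4, 5, 6). The citronellal branch has 4 steps.

**Step 6 (the new reaction).**
- The perester may oxidise the phosphine or be reduced by Cu–H.
- C–OtBu elimination or protonation of the alkylcopper may compete.
- The catalyst has to override any substrate bias toward the cis isomer.

The fallback uses known chemistry only, sets out from 12 and returns at 15. CO2H and OH are masked with N,O-bis(trimethylsilyl)acetamide to give the bis(trimethylsilyl) alkene F1. The established cobalt-catalysed asymmetric anti-Markovnikov hydroboration of 1,1-disubstituted aryl alkenes (chiral iminopyridine–oxazoline·CoCl2, NaBHEt3, HBpin, THF) then gives the primary pinacol boronate F2. Oxidation with NaBO3·4H2O in THF–H2O converts C–B to C–O and removes the silyl groups, giving the hydroxy acid F3. Vinyl acetate and immobilised Candida antarctica lipase B then acetylate only the primary alcohol, which gives 15.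

**Step 4 (annulation).**
- The acyclic vinylogous donor is far less proven than benzylic Hauser donors.
- Attack through the ester alpha carbon, enolisation of 9, or slow ring closure could stall the reaction.

The fallback sets out from 9 and returns at 11. Alpha-iodination (I2, pyridine, CH2Cl2) gives the 2-iodo enone F4. A Brassard-type Diels–Alder reaction and aromatisation follows, using commercial 1-methoxy-1,3-bis(trimethylsilyloxy)buta-1,3-diene (toluene, heat, then silica). This gives the 6,8-dihydroxy-1-tetralone F5. The non-chelated C6 hydroxyl is triflated selectively (PhNTf2, K2CO3) to give the aryl triflate F6. Hydroxycarbonylation (Pd(OAc)2, dppf, KOAc, CO, DMSO, 60 °C) then gives 11.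

**Step 5 (methylenation).**
- The ketone is peri-hindered and is deactivated as its phenoxide/carboxylate.
- It may therefore enolise rather than react with the ylide.

The fallback sets out from 11 and returns at 12. It replaces ylide chemistry with a non-basic 1,2-addition and elimination (Peterson route). Me3SiCH2MgCl with CeCl3 (5 equiv, THF, −78 °C to 0 °C) gives the beta-hydroxysilane F7. KH in THF, or brief stirring with silica gel, then eliminates regiospecifically to the exocyclic alkene 12.

Further compounds
F1 | step 6 | bis(trimethylsilyl) alkene (TMS ester and TMS ether of 12) | C=C1CC[C@@H]([C@@H](C)CCC=C(C)C)c2cc(C(=O)O[Si](C)(C)C)cc(O[Si](C)(C)C)c21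
F2 | step 6 | primary pinacol boronate (1,4-trans, bis-TMS) | CC1(C)OB(C[C@@H]2CC[C@@H]([C@@H](C)CCC=C(C)C)c3cc(C(=O)O[Si](C)(C)C)cc(O[Si](C)(C)C)c32)OC1(C)C
F3 | step 6 | hydroxy acid (deacetyl target) | OC[C@@H]1CC[C@@H]([C@@H](C)CCC=C(C)C)c2cc(C(=O)O)cc(O)c21
F4 | step 4 | 2-iodo enone | O=C1CC[C@@H]([C@@H](C)CCC=C(C)C)C=C1I
F5 | step 4 | 6,8-dihydroxy-1-tetralone | O=C1CC[C@@H]([C@@H](C)CCC=C(C)C)c2cc(O)cc(O)c21
F6 | step 4 | aryl triflate (C6–OTf, C8–OH) | O=C1CC[C@@H]([C@@H](C)CCC=C(C)C)c2cc(OS(=O)(=O)C(F)(F)F)cc(O)c21
F7 | step 5 | beta-hydroxysilane (C1 epimers) | C[Si](C)(C)CC1(O)CC[C@@H]([C@@H](C)CCC=C(C)C)c2cc(C(=O)O)cc(O)c21
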